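**Strategy.** The whole plan rests on making the chromanone ring (O1, C2, C3, C4, C4a, C8a) from a five-membered benzofuran-3(2H)-one by one-carbon insertion. The precursor is the racemic 2-bromomethyl-2-phenylbenzofuranone 9: its CH2 radical adds to the ring carbonyl, the bond from the quaternary carbon to that carbonyl breaks, and the CH2 ends up as C3 (1,2-acyl shift). The step exploits C2: flanked by O1 and the 2-phenyl group it becomes a stabilised, planar radical, so both enantiomers of 9 converge, and a homochiral thiol delivers hydrogen to one face, setting C2 (R) in the same operation. The C8 side chain is attached last by a catalyst-controlled Friedel–Crafts-type Michael addition to isopentylidene-syncarpic acid.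

Key step: step 6

Remarks on the chemistry: compounds 6–9 are racemates (no descriptor in their SMILES), which is intended because step 6 is stereoconvergent. For the two chiral catalysts (steps 6 and 11) the face that must be attacked is stated; the enantiomer or pseudo-enantiomer taken is the one that proves to direct attack to that face. Syncarpic acid is made (steps 8 and 9) rather than assumed to be purchasable.

Step 1
Reactants: 1 2-methylbenzene-1,3-diol (2-methylresorcinol)
Product: 2 2-methyl-1,3-di(propan-2-yloxy)benzene
Conditions: 2-bromopropane (3 equiv), K2CO3, DMF, 70 °C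
Reagents that add atoms: 2-bromopropane, CC(C)Br
Why: Williamson etherification of both phenols; isopropyl ethers should survive the borylation, Friedel–Crafts and radical steps and are cleaved later by BCl3.

Step 2
Reactants: 2 2-methyl-1,3-di(propan-2-yloxy)benzene
Product: 4 4-methyl-3,5-di(propan-2-yloxy)phenol, via aryl pinacol boronate 3 (not isolated)
Conditions: B2pin2 (1.0 equiv), [Ir(cod)OMe]2 (1.5 mol%), dtbpy (3 mol%), THF, 80 °C; then Oxone, acetone–H2O, rt
Reagents that add atoms: bis(pinacolato)diboron, CC1(C)OB(OC1(C)C)B1OC(C)(C)C(C)(C)O1 (boron of intermediate 3 only); potassium peroxymonosulfate (Oxone), [K+].[O-]S(=O)(=O)OO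
Why: Sterically controlled Ir-catalysed C–H borylation should occur only at C5, the one C–H not ortho to a substituent, and oxidation of the C–B bond in the same flask gives the phenol whose oxygen, para to the methyl group, becomes O1.

Step 3
Reactants: 4 4-methyl-3,5-di(propan-2-yloxy)phenol; 5 2-bromo-2-phenylacetic acid (racemic)
Product: 6 rac-2-[4-methyl-3,5-di(propan-2-yloxy)phenoxy]-2-phenylacetic acid
Conditions: NaH (2.2 equiv), THF, 0 → 60 °C; aq. HCl work-up
Reagents that add atoms: none
Why: Williamson-type SN2 displacement of the benzylic, carbonyl-activated bromide of the carboxylate by the phenoxide forms the O1–C2 bond; the configuration of this centre is irrelevant.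

Step 4
Reactants: 6 rac-2-[4-methyl-3,5-di(propan-2-yloxy)phenoxy]-2-phenylacetic acid
Product: 8 rac-5-methyl-2-phenyl-4,6-di(propan-2-yloxy)-1-benzofuran-3(2H)-one, via mixed trifluoroacetic anhydride 7 (not isolated)
Conditions: TFAA (2 equiv), CH2Cl2, 0 °C → rt, N2; then MeOH/aq. NaHCO3
Reagents that add atoms: trifluoroacetic anhydride, O=C(OC(=O)C(F)(F)F)C(F)(F)F (acyl group of intermediate 7 only)
Why: Intramolecular Friedel–Crafts acylation through the mixed anhydride; the two positions ortho to the aryloxy oxygen are equivalent and strongly activated, so one benzofuranone should form (five-membered ring closure), which is kept under nitrogen because 2-aryl-benzofuranones autoxidise.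

Step 5
Reactants: 8 rac-5-methyl-2-phenyl-4,6-di(propan-2-yloxy)-1-benzofuran-3(2H)-one
Product: 9 rac-2-(bromomethyl)-5-methyl-2-phenyl-4,6-di(propan-2-yloxy)-1-benzofuran-3(2H)-one
Conditions: NaH (1.1 equiv), CH2Br2 (15 equiv), THF–DMPU, 0 → 45 °C, degassed, dark
Reagents that add atoms: dibromomethane, BrCBr
Why: Enolate C-alkylation with excess dibromomethane, the usual way to make Dowd–Beckwith precursors; the soft, stabilised C2 of the 2-aryl-benzofuranone enolate should react at carbon and create the quaternary centre bearing the radical precursor.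

Step 6
Reactants: 9 rac-2-(bromomethyl)-5-methyl-2-phenyl-4,6-di(propan-2-yloxy)-1-benzofuran-3(2H)-one
Product: 10 (2R)-6-methyl-2-phenyl-5,7-di(propan-2-yloxy)-2,3-dihydro-4H-chromen-4-one
Conditions: Et3SiH (3 equiv), 2,3,4,6-tetra-O-acetyl-1-thio-β-glucopyranose (5 mol%, enantiomer that gives the 2R product), AIBN (10 mol%, in portions), PhCF3 (0.02 M), 65 °C, degassed
Reagents that add atoms: none
Why: Proposed new method: a silyl radical (thiyl/silane chain, polarity-reversal catalysis) abstracts Br from 9, the primary radical adds 3-exo-trig to the furanone carbonyl, and the benzylic cyclopropyloxy radical undergoes β-scission of the bond between the quaternary carbon and the carbonyl carbon, so the exocyclic CH2 becomes C3 and the five-membered ring (O1, C2, C3, C3a, C7a of the benzofuranone) grows to the six-membered pyranone by a net 1,2-acyl shift (Dowd–Beckwith ring expansion; the only ring closure is the transient 3-exo one). The ring-expanded radical at C2 is planar and stabilised by O1 and the phenyl group, so both enantiomers of 9 give the same intermediate, which should be reduced only by the homochiral thiol; delivery of S–H to the Si face of C2 gives 2R (catalyst control, enantioselective hydrogen-atom transfer). The closest known reactions are the Dowd–Beckwith expansion of α-halomethyl ketones and thiol-catalysed silane reductions in which homochiral carbohydrate thiols transfer hydrogen enantioselectively to cyclic α-oxygenated radicals; their combination on a flavanone C2 radical has not been shown. The step needs acyl migration to beat phenyl (neophyl) migration, ring expansion to precede reduction, and the thiol rather than the silane to be the H donor. These should be secured, in turn, by the aryl ketone (1,2-acyl shifts are known to be about two orders of magnitude faster than 1,2-phenyl shifts), by the low thiol concentration, and by the strong, hydridic Si–H bond of Et3SiH, which should not reduce a stabilised benzylic radical.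

Step 7
Reactants: 10 (2R)-6-methyl-2-phenyl-5,7-di(propan-2-yloxy)-2,3-dihydro-4H-chromen-4-one
Product: 11 (2R)-5,7-dihydroxy-6-methyl-2-phenyl-2,3-dihydro-4H-chromen-4-one
Conditions: BCl3 (5 equiv), CH2Cl2, −78 → 0 °C; MeOH/aq. NaHCO3 quench
Reagents that add atoms: none
Why: Lewis-acid cleavage of isopropyl aryl ethers (chelation-assisted at O5); the ring C2–O1 bond belongs to a vinylogous ester and should not ionise under these conditions, so C2 should keep its configuration.

Step 8
Reactants: 12 1-(2,4,6-trihydroxyphenyl)ethanone
Product: 13 2-acetyl-3-hydroxy-4,4,6,6-tetramethylcyclohex-2-ene-1,5-dione (acetylsyncarpic acid)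
Conditions: NaOMe (5 equiv), MeI (6 equiv), MeOH, 0 °C → reflux; aq. HCl work-up
Reagents that add atoms: iodomethane, CI
Why: Exhaustive dearomatising C-methylation of the acylphloroglucinol enolate; the acetyl group blocks the third ring carbon, so four methyl groups should enter at the two free positions.

Step 9
Reactants: 13 2-acetyl-3-hydroxy-4,4,6,6-tetramethylcyclohex-2-ene-1,5-dione
Product: 14 2,2,4,4-tetramethylcyclohexane-1,3,5-trione (syncarpic acid)
Conditions: 6 M aq. HCl, reflux
Reagents that add atoms: none
Why: Acid-mediated retro-Claisen deacylation of the β-triketone removes the acetyl group as acetic acid.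

Step 10
Reactants: 14 2,2,4,4-tetramethylcyclohexane-1,3,5-trione; 15 3-methylbutanal
Product: 16 2,2,4,4-tetramethyl-6-(3-methylbutylidene)cyclohexane-1,3,5-trione
Conditions: piperidine (10 mol%), CH2Cl2, 4 Å MS, 0 °C → rt; used at once
Reagents that add atoms: none
Why: Knoevenagel condensation; the flanking gem-dimethyl groups slow the addition of a second trione, so the alkylidene trione should be obtainable and is used without storage.

Step 11
Reactants: 11 (2R)-5,7-dihydroxy-6-methyl-2-phenyl-2,3-dihydro-4H-chromen-4-one; 16 2,2,4,4-tetramethyl-6-(3-methylbutylidene)cyclohexane-1,3,5-trione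
Product: 17 (2R)-5,7-dihydroxy-8-[(1S)-1-(2-hydroxy-3,3,5,5-tetramethyl-4,6-dioxocyclohex-1-en-1-yl)-3-methylbutyl]-6-methyl-2-phenyl-2,3-dihydro-4H-chromen-4-one (CNP0249552.1)
Conditions: quinine- or quinidine-derived 3,5-bis(trifluoromethyl)phenyl squaramide (10 mol%, pseudo-enantiomer that delivers 17), toluene, −20 °C
Reagents that add atoms: none
Why: Organocatalytic Friedel–Crafts-type Michael addition: C8 is the only free nucleophilic carbon of the A ring (C6 carries the methyl group), and the bifunctional catalyst (squaramide on the 1,3-dione of 16, amine on the 7-OH) should direct the aryl carbon to the Re face of the alkylidene carbon, which sets the side-chain methine (S) under catalyst control while C2 is untouched at this low basicity and temperature.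

**Compound list**

1 | 2-methylbenzene-1,3-diol | Cc1c(O)cccc1O | starting material
2 | 2-methyl-1,3-di(propan-2-yloxy)benzene | Cc1c(OC(C)C)cccc1OC(C)C | intermediate
3 | 2-[4-methyl-3,5-di(propan-2-yloxy)phenyl]-4,4,5,5-tetramethyl-1,3,2-dioxaborolane | Cc1c(OC(C)C)cc(B2OC(C)(C)C(C)(C)O2)cc1OC(C)C | intermediate (not isolated)
4 | 4-methyl-3,5-di(propan-2-yloxy)phenol | Cc1c(OC(C)C)cc(O)cc1OC(C)C | intermediate
5 | 2-bromo-2-phenylacetic acid (racemic) | OC(=O)C(Br)c1ccccc1 | starting material
6 | rac-2-[4-methyl-3,5-di(propan-2-yloxy)phenoxy]-2-phenylacetic acid | Cc1c(OC(C)C)cc(OC(C(=O)O)c2ccccc2)cc1OC(C)C | intermediate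
7 | mixed anhydride of 6 with trifluoroacetic acid (racemic) | Cc1c(OC(C)C)cc(OC(C(=O)OC(=O)C(F)(F)F)c2ccccc2)cc1OC(C)C | intermediate (not isolated)
8 | rac-5-methyl-2-phenyl-4,6-di(propan-2-yloxy)-1-benzofuran-3(2H)-one | O=C1C(c2ccccc2)Oc2cc(OC(C)C)c(C)c(OC(C)C)c21 | intermediate
9 | rac-2-(bromomethyl)-5-methyl-2-phenyl-4,6-di(propan-2-yloxy)-1-benzofuran-3(2H)-one | O=C1C(CBr)(c2ccccc2)Oc2cc(OC(C)C)c(C)c(OC(C)C)c21 | intermediate
10 | (2R)-6-methyl-2-phenyl-5,7-di(propan-2-yloxy)-2,3-dihydro-4H-chromen-4-one | Cc1c(OC(C)C)cc2c(c1OC(C)C)C(=O)C[C@H](c1ccccc1)O2 | intermediate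
11 | (2R)-5,7-dihydroxy-6-methyl-2-phenyl-2,3-dihydro-4H-chromen-4-one | Cc1c(O)cc2c(c1O)C(=O)C[C@H](c1ccccc1)O2 | intermediate
12 | 1-(2,4,6-trihydroxyphenyl)ethanone | CC(=O)c1c(O)cc(O)cc1O | starting material
13 | 2-acetyl-3-hydroxy-4,4,6,6-tetramethylcyclohex-2-ene-1,5-dione | CC(=O)C1=C(O)C(C)(C)C(=O)C(C)(C)C1=O | intermediate
14 | 2,2,4,4-tetramethylcyclohexane-1,3,5-trione | CC1(C)C(=O)CC(=O)C(C)(C)C1=O | intermediate
15 | 3-methylbutanal | CC(C)CC=O | starting material
16 | 2,2,4,4-tetramethyl-6-(3-methylbutylidene)cyclohexane-1,3,5-trione | CC(C)CC=C1C(=O)C(C)(C)C(=O)C(C)(C)C1=O | intermediate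
17 | (2R)-5,7-dihydroxy-8-[(1S)-1-(2-hydroxy-3,3,5,5-tetramethyl-4,6-dioxocyclohex-1-en-1-yl)-3-methylbutyl]-6-methyl-2-phenyl-2,3-dihydro-4H-chromen-4-one | Cc1c(O)c2c(c([C@H](CC(C)C)C3=C(O)C(C)(C)C(=O)C(C)(C)C3=O)c1O)O[C@@H](c1ccccc1)CC2=O | target

**Totals.** Total step count: 11. Longest linear sequence: 8 steps (steps 1–7, then step 11); the syncarpic branch is steps 8–10.

**Steps most likely to fail**

Step 6 (Proposed new method). The hydrogen-atom transfer may discriminate the two faces of the C2 radical poorly. The primary radical may also be reduced before it rearranges, and thiyl radicals may re-abstract the C2 hydrogen of the product and erode its enantiopurity. Fallback with known chemistry: setting out from 9, tin hydride reduction (Bu3SnH, AIBN, benzene, 80 °C, slow addition) should give the racemic flavanone F1 by the ordinary Dowd–Beckwith expansion. Kinetic resolution by asymmetric transfer hydrogenation (Rh(III)– or Ru(II)–TsDPEN, HCO2H/Et3N), with the catalyst antipode that reduces the 2S ketone to the cis-flavan-4-ol F2, should leave the 2R ketone. This is 10, and the route continues with step 7.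

Step 11. Facial selectivity at the alkylidene carbon may be poor, the acidic enol product may inhibit the basic catalyst, and the new centre may epimerise by retro-Michael reaction. Fallback: setting out from 11 and 16, the addition is run without a chiral catalyst (Et3N or no additive, CH2Cl2, rt), which should give 17 together with its side-chain epimer F3. Because C2 is fixed the two are diastereomers and are separated by preparative HPLC, and F3 is recycled by retro-Michael/Michael equilibration under the same conditions. The route ends at 17.

Step 5. The ambident enolate may be alkylated at oxygen, a second enolate may displace the remaining bromide, and C2 may autoxidise. Fallback: setting out from 8, aldol hydroxymethylation with aqueous formaldehyde (cat. K2CO3, THF) should give the hydroxymethyl ketone F4, and Appel bromination (CBr4, PPh3, CH2Cl2) converts it into 9.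

**Further compounds**

F1 | step 6 | rac-6-methyl-2-phenyl-5,7-di(propan-2-yloxy)-2,3-dihydro-4H-chromen-4-one | Cc1c(OC(C)C)cc2c(c1OC(C)C)C(=O)CC(c1ccccc1)O2
F2 | step 6 | (2S,4S)-6-methyl-2-phenyl-5,7-di(propan-2-yloxy)-3,4-dihydro-2H-chromen-4-ol (cis) | Cc1c(OC(C)C)cc2c(c1OC(C)C)[C@@H](O)C[C@@H](c1ccccc1)O2
F3 | step 11 | (2R)-5,7-dihydroxy-8-[(1R)-1-(2-hydroxy-3,3,5,5-tetramethyl-4,6-dioxocyclohex-1-en-1-yl)-3-methylbutyl]-6-methyl-2-phenyl-2,3-dihydro-4H-chromen-4-one | Cc1c(O)c2c(c([C@@H](CC(C)C)C3=C(O)C(C)(C)C(=O)C(C)(C)C3=O)c1O)O[C@@H](c1ccccc1)CC2=O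
F4 | step 5 | rac-2-(hydroxymethyl)-5-methyl-2-phenyl-4,6-di(propan-2-yloxy)-1-benzofuran-3(2H)-one | O=C1C(CO)(c2ccccc2)Oc2cc(OC(C)C)c(C)c(OC(C)C)c21
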